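The ratio of target lost to starting material lost reads 0.851 in oak from 4.00 h to 8.00 h, and 0.916 in cedar from 3.00 h to 30.0 h. Both lie near one, so late in these runs the two seem to fall together, one of each.

common to all: starting material 0.12 M; free catalyst 0.2 mol%

| flask | partner | second substrate | remark | time |
|---|---|---|---|---|
| oak | 1.2 equiv (fed, over 30 min) | 1 equiv | the very flask that is asked about, followed so far; the fed solution adds 0.20 times the starting volume |  |
| cedar | 2.4 equiv (fed, over 30 min) | 1 equiv | run made earlier; the fed solution adds 0.20 times the starting volume |  |
| flask | 1.20 equiv (fed, over 30 min) | 1.00 equiv | the fed solution adds 0.20 times the starting volume | 2.0 d |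

| run | time / h | target / % | starting material / % |
|---|---|---|---|
| oak | 0.833 | 42.9 | 51.2 |
| oak | 2.00 | 47.2 | 36.3 |
| oak | 4.00 | 45.0 | 27.3 |
| oak | 6.00 | 39.6 | 21.8 |
| oak | 8.00 | 37.6 | 18.6 |
| cedar | 3.00 | 60.9 | 18.6 |
| cedar | 8.00 | 51.4 | 9.4 |
| cedar | 15.0 | 47.5 | 4.8 |
| cedar | 25.0 | 44.8 | 1.7 |
| cedar | 30.0 | 44.5 | 0.7 |

(each reading ± 0.5 percentage points)

- time up to 2.0 d at which target stands highest
- the amount of target, in percent of the starting material charged, at that time

- charges are per starting volume, the dose included; the dosed solution carries all of it

From 4.00 h on, oak's target minus starting material averages 18 percentage points. This gap, target minus starting material at one moment, begins at minus 100 and climbs while starting material turns into target. It holds still under one-for-one loss, and at zero starting material target equals it. Oak's gap reads 11 points at 2.00 h, so it is still climbing there, and afterwards target heads down towards the gap. My own reckoning therefore puts the top near 0.083 d, at about 47 %.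

The forecast gives 47.6 % at 0.1 d, reasoning “I therefore expect no later rise in oak”.

The flask gives 48.0 % at 0.0732 d, a height close to the forecast's but earlier.

    second substrate + partner + free catalyst → free catalyst + second product (k = 1.34 × 10⁵ M⁻² h⁻¹)
    starting material + partner + free catalyst → free catalyst + target (k = 1.42 × 10⁵ M⁻² h⁻¹)
    partner + free catalyst → spent catalyst (k = 22.4 M⁻¹ h⁻¹)
    starting material + target → side product (k = 2.24 M⁻¹ h⁻¹)

At 2.00 d the flask's gap stands at 19 points, and at 20.0 d target holds 19.1 % with starting material at 0 %. Oak lifted the gap by 118 times the starting material charged, on its partner charge. Scaled by partner, the other charges as in the flask, a neighbour with 0.300 equiv of partner reaches −70 points, a negative gap, so this reckoning sends target towards zero while starting material stays. That neighbour ends at 2.00 d with target at 0.00779 % and starting material at 69.3 %.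

The runs were computed with made-up constants; noise was put on by code.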